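Abbreviations: prenyl = 3-methylbut-2-en-1-yl, MOM = methoxymethyl, THP = tetrahydro-2H-pyran-2-yl, TBS = tert-butyldimethylsilyl. Compound numbers are those of the steps below.

## Analysis of the target

The target is an isoflavanone: a chroman-4-one (benzene ring A fused to the oxygen heterocycle, ring C) that carries the aryl ring B on C3. Ring A has hydroxyls at C5 and C7 with a prenyl group between them at C6; ring B has a 3-hydroxyl, a 4-methoxyl and a 5-prenyl group. The only stereocentre is C3, of S configuration (CIP order C4 > C2 > aryl > H); it is benzylic and α to the C4 carbonyl, so it racemises by enolisation, fast in base and more slowly in acid. The sensitive groups are the two trisubstituted alkenes (protonation leads to chromans by attack of a neighbouring oxygen; they also react with electrophilic carbenes, halogens and oxidants), three phenols, one of them chelated to C4=O, and one methyl ether that must survive while the other oxygens are freed. The difficulties are regiochemical (6-prenyl and not 8-prenyl, 3-aryl and not 2-aryl, a 1,3,4,5-substituted ring B) and stereochemical (one labile centre that must be set late). Two features carry the plan. Formally excising C3 together with ring B joins C2 directly to C4 and leaves a benzofuran-3(2H)-one, so ring C is a coumaranone into which one aryl-substituted carbon has been inserted. Ring A, with its prenyl group flanked by O5 and O7 and with O1 para to it, maps onto a C2-symmetric 3,5-dioxygenated 4-prenylphenol, so the 6/8 question never arises.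

## Retrosynthetic reasoning

**31 from 30.** The last bonds cut are the three O–CH2OMe bonds. The phenols stay masked as acetals through every organometallic and basic step, and the unmasking has to be short and aprotic because C3 is already in place.

**30 from 29, and 29 from 27.** The C3–H bond is cut next. C3 is the only stereocentre and is epimerisable, so it is made as late as possible, by catalyst-controlled protonation of the silyl enol ether 29. Compound 29 comes from the flat isoflavone 27 by delivery of hydride to C2 and O-silylation of enolate 28. All earlier intermediates are then achiral at C3 and can be handled without regard to enolisation.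

**27 from 26 and 3.** The aryl–CH2 bond of the ring-B prenyl group is cut, leaving bromide as a placeholder. This keeps a second nucleophilic alkene out of the carbene step; the forward reaction is a cross-coupling of an allylic zinc reagent made from 3, which must deliver the linear isomer.

**26 from 14 and 22 (key disconnection).** C2–C3 and C3–C4 are cut at once, which removes C3 with ring B and contracts ring C to the silyloxybenzofuran 14. The forward reaction has carbene 23, released from diazirine 22, add across the enol ether bond of 14; cyclopropane 24 then opens to the six-membered cation 25, which loses its silyl group. This is preferred to cutting C3–C1' (a cross-coupling that needs a 3-halochromone) or C4–C4a (an acid-mediated acylation) because the aryl group arrives already bonded to the inserted carbon, and both partners are simple aromatic compounds.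

**14 from 13, 13 from 11, 11 from 8 and 9.** The O–Si bond, the O1–C2 bond and the C4–C4a bond are cut in turn. Closing the five-membered ring by acid-mediated acylation of ring A with a tethered carboxyl group would need conditions that destroy MOM ethers and prenyl groups. The ring is therefore closed in the opposite order: aryllithium 10 is acylated by Weinreb amide 9, and the phenoxide of 12 then displaces chloride. O1 needs a protecting group that directs lithiation yet comes off in the presence of MOM ethers, which is the role of the THP group in 8.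

**8 from 7, 7 from 5, 5 from 2 and 3, 2 from 1.** The C–O bond para to the prenyl group is cut back to a C–H bond. In 5 that hydrogen is the only one without an ortho neighbour, so sterically governed borylation and oxidation should install O1 without any differentiation of three like oxygens. The prenyl group is cut from the position between the two acetal oxygens of 2, where directed lithiation is unambiguous. Everything up to 10 is symmetric, so the 6-prenyl pattern is fixed by construction.

**22 from 21, 21 from 19, 19 from 18, and 18 back to 15.** The N=N and C–Cl bonds are cut back to amidine 21 (oxidative N–N bond formation), the amidine to nitrile 19, and the nitrile to aldehyde 18. The ring-B oxygen pattern comes from 15 by moving the methyl group from O3 to O4 (16, 17) and protecting the freed hydroxyl.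

## Alternatives that were turned down

Alternative 1: The C2–C3 bond is cut and C2 is traced back to the methyl group of an aryl methyl ether on ring A. In the forward direction the diazoketone A2, with a chiral dirhodium tetracarboxylate Rh2(O2CR*)4 (divalent rhodium), would lose N2 and the carbene at C3 would insert into an O-methyl C–H bond to close ring C and give the silyl-protected isoflavanone A1. In its favour, ring closure and the C3 configuration are achieved in one catalytic step with both prenyl groups already in place, so the endgame is shorter than the one chosen here; on step economy after the key step it is the stronger plan. Against it, the carbene sits five atoms from the methoxy oxygen, so oxonium ylide formation and a 1,2-shift to a 2-methylcoumaranone compete directly with insertion into a primary C–H bond. Two prenyl alkenes are open to cyclopropanation, and the new centre is α to the ketone and would be exposed to the Lewis-acidic catalyst and then to fluoride during desilylation of A1. A2 also needs ring A with one methyl ether and two silyl ethers, which brings back the differentiation of three like oxygens. The chosen route gives up the one-step stereocontrol and in return has a ring closure whose regiochemistry cannot go wrong and a stereocentre made separately on a flat precursor.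

Alternative 2: Ring A is dismantled completely, cutting C8–C8a, C5–C6, C7–C8 and C4a–C5. Irradiation of the pyranone diazoketone A4 with the prenyl-bearing siloxyalkyne A5 would trigger a Wolff rearrangement, ketene–alkyne cycloaddition, four-electron ring opening and six-electron ring closure to give isoflavone A3. This places 5-OH, 6-prenyl and 7-silyloxy by construction, differentiates O5 from O7, needs no cross-coupling for either prenyl group, and forms four bonds in one operation; on bond count and ring-A regiocontrol it is at least as strong as the chosen plan. Against it, A4 is a densely functionalised heterocycle and A5 a labile ynol ether, each needing its own synthesis. Ultraviolet light meets a pyranone chromophore and two alkenes, and the ketene intermediates can be intercepted by them. A3 still lacks the stereocentre, so the same reduction and protonation must follow. The chosen route starts from an intact, symmetric aromatic ring A and confines the untested chemistry to a two-bond event.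

Alternative 3: The C4–C4a bond is cut. The (S)-configured acid A7 would be activated as a mixed anhydride with a perfluorinated acid anhydride and would acylate ring A ortho to O1 to give chromanone A6, which is the same compound as 30. The closure is a classical six-membered Friedel–Crafts acylation onto a symmetric ring, it starts from the same phenol 7, and it needs no reaction without precedent; on that point it is stronger than the chosen plan, and it reaches 30 without a reduction step. Against it, the stereocentre of A7 is benzylic and α to the activated carboxyl, so ketene formation can racemise it, and the product ketone then sits in strong acid. The same acid threatens the MOM ethers and can cyclise the prenyl groups onto their neighbouring oxygens. Enantiopure A7 needs its own asymmetric synthesis, and as a 3-aryloxy-2-arylpropanoate it is prone to β-elimination of the aryloxide under base. The chosen route creates C3 only after all strongly acidic and basic steps are over and forms ring C in a buffered, nearly neutral medium.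

Key step: step 14

Remark on the chemistry: the sense of induction of the chiral Brønsted acid on 29 cannot be derived from structure alone. The catalyst enantiomer that furnishes the (3S)-ketone in a trial is the one used.

## Route

Step 1
Reactants: 1 resorcinol
Product: 2 1,3-bis(methoxymethoxy)benzene
Conditions: NaH, MOMCl, DMF, 0 °C → rt
Reagents that add atoms: chloromethyl methyl ether, COCCl
Why: Williamson-type alkylation of both phenoxides gives the bis-acetal, whose MOM groups later direct lithiation and survive all basic and organometallic steps.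

Step 2
Reactants: 2 1,3-bis(methoxymethoxy)benzene; 3 prenyl bromide
Product: 5 1,3-bis(methoxymethoxy)-2-(3-methylbut-2-en-1-yl)benzene, via aryllithium 4 (not isolated)
Conditions: n-BuLi, THF, 0 °C → rt; CuI (10 mol%), 3, −78 °C → rt
Reagents that add atoms: n-butyllithium, CCCC[Li] (lithium of intermediate 4 only)
Why: Directed ortho-metalation should occur at the position between the two acetal oxygens, and copper-catalysed SN2 allylation with 3 should give the linear prenyl arene. The prenyl group then lies between two identical oxygens.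

Step 3
Reactants: 5 1,3-bis(methoxymethoxy)-2-(3-methylbut-2-en-1-yl)benzene
Product: 7 3,5-bis(methoxymethoxy)-4-(3-methylbut-2-en-1-yl)phenol, via pinacol arylboronate 6 (not isolated)
Conditions: [Ir(OMe)(cod)]2 (1.5 mol%), dtbpy, B2pin2, THF, 70 °C; then 30% H2O2, aq NaOH, 0 °C
Reagents that add atoms: bis(pinacolato)diboron, CC1(C)OB(OC1(C)C)B1OC(C)(C)C(C)(C)O1 (boron of intermediate 6 only); hydrogen peroxide, OO
Why: Sterically governed C–H borylation should take the only C–H bond without an ortho substituent, para to the prenyl group. Alkaline peroxide then turns C–B into C–O without epoxidising the trisubstituted alkene.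

Step 4
Reactants: 7 3,5-bis(methoxymethoxy)-4-(3-methylbut-2-en-1-yl)phenol
Product: 8 2-[3,5-bis(methoxymethoxy)-4-(3-methylbut-2-en-1-yl)phenoxy]tetrahydro-2H-pyran (racemic)
Conditions: 3,4-dihydro-2H-pyran, PPTS (cat.), CH2Cl2, rt
Reagents that add atoms: 3,4-dihydro-2H-pyran, C1=COCCC1
Why: Acid-catalysed addition of the phenol to the enol ether gives a THP acetal that directs the next lithiation and is cleaved under conditions that leave MOM ethers intact.

Step 5
Reactants: 8 2-[3,5-bis(methoxymethoxy)-4-(3-methylbut-2-en-1-yl)phenoxy]tetrahydro-2H-pyran; 9 2-chloro-N-methoxy-N-methylacetamide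
Product: 11 2-chloro-1-[2,4-bis(methoxymethoxy)-3-(3-methylbut-2-en-1-yl)-6-(tetrahydro-2H-pyran-2-yloxy)phenyl]ethan-1-one, via aryllithium 10 (not isolated)
Conditions: n-BuLi, TMEDA, THF, 0 °C; then 9, −78 → −20 °C; aq NH4Cl
Reagents that add atoms: n-butyllithium, CCCC[Li] (lithium of intermediate 10 only)
Why: The two remaining ring hydrogens are equivalent and each lies between two acetal oxygens, so directed ortho-metalation is regiochemically unambiguous. Acylation by the Weinreb amide stops at the ketone (Weinreb ketone synthesis) and forms the future C4–C4a bond.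

Step 6
Reactants: 11 2-chloro-1-[2,4-bis(methoxymethoxy)-3-(3-methylbut-2-en-1-yl)-6-(tetrahydro-2H-pyran-2-yloxy)phenyl]ethan-1-one
Product: 13 4,6-bis(methoxymethoxy)-5-(3-methylbut-2-en-1-yl)benzofuran-3(2H)-one, via free phenol 12 (not isolated)
Conditions: PPTS, MeOH, rt; then NaOAc, 50 °C
Reagents that add atoms: none
Why: Mild acetal exchange should remove only the THP group, and the freed phenoxide closes the five-membered ring by intramolecular SN2 displacement of chloride (5-exo-tet), the classical coumaranone closure. No acid strong enough to harm MOM or prenyl groups is involved.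

Step 7
Reactants: 13 4,6-bis(methoxymethoxy)-5-(3-methylbut-2-en-1-yl)benzofuran-3(2H)-one
Product: 14 tert-butyl{[4,6-bis(methoxymethoxy)-5-(3-methylbut-2-en-1-yl)benzofuran-3-yl]oxy}dimethylsilane
Conditions: TBSOTf, Et3N, CH2Cl2, −78 → 0 °C
Reagents that add atoms: tert-butyldimethylsilyl trifluoromethanesulfonate, CC(C)(C)[Si](C)(C)OS(=O)(=O)C(F)(F)F
Why: Soft enolisation towards the aromatic benzofuran and O-silylation give the electron-rich enol ether double bond that the carbene step needs. Amine base and low temperature keep the silyl triflate from attacking the MOM ethers.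

Step 8
Reactants: 15 5-bromovanillin
Product: 16 3-bromo-4,5-dihydroxybenzaldehyde
Conditions: AlCl3, pyridine, CH2Cl2, reflux; aq HCl
Reagents that add atoms: none
Why: Lewis acid-assisted demethylation: aluminium chelated between the phenoxide and the neighbouring methoxy oxygen activates the methyl group for SN2 attack by pyridine.

Step 9
Reactants: 16 3-bromo-4,5-dihydroxybenzaldehyde
Product: 17 3-bromo-5-hydroxy-4-methoxybenzaldehyde
Conditions: MeI (1.1 equiv), Li2CO3, DMF, 40 °C
Reagents that add atoms: iodomethane, CI
Why: The 4-hydroxyl, para to the aldehyde and ortho to bromine, is the more acidic one, so a weak base should form its phenoxide selectively and Williamson methylation should occur there.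

Step 10
Reactants: 17 3-bromo-5-hydroxy-4-methoxybenzaldehyde
Product: 18 3-bromo-4-methoxy-5-(methoxymethoxy)benzaldehyde
Conditions: MOMCl, i-Pr2NEt, CH2Cl2, 0 °C → rt
Reagents that add atoms: chloromethyl methyl ether, COCCl
Why: Acetal protection of the remaining phenol under amine base; the same group is used on ring A so that one final deprotection suffices.

Step 11
Reactants: 18 3-bromo-4-methoxy-5-(methoxymethoxy)benzaldehyde
Product: 19 3-bromo-4-methoxy-5-(methoxymethoxy)benzonitrile
Conditions: I2, 28% aq NH3, THF, rt
Reagents that add atoms: ammonia, N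
Why: Condensation with ammonia gives the aldimine, iodine oxidises it to the N-iodo imine, and loss of HI gives the nitrile. The medium stays basic, which suits the MOM ether.

Step 12
Reactants: 19 3-bromo-4-methoxy-5-(methoxymethoxy)benzonitrile
Product: 21 3-bromo-4-methoxy-5-(methoxymethoxy)benzamidine hydrochloride, via lithium N,N'-bis(trimethylsilyl)amidinate 20 (not isolated)
Conditions: LiN(SiMe3)2, THF, 0 °C → rt; then MeOH, NH4Cl, 0 °C → rt
Reagents that add atoms: lithium bis(trimethylsilyl)amide, C[Si](C)(C)N([Li])[Si](C)(C)C; ammonium chloride, [NH4+].[Cl-]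
Why: Addition of the silylamide to the nitrile gives the silylated amidinate; methanolysis of the N–Si bonds and protonation by ammonium chloride should give the amidinium chloride without exposing the MOM ether to mineral acid.

Step 13
Reactants: 21 3-bromo-4-methoxy-5-(methoxymethoxy)benzamidine hydrochloride
Product: 22 3-[3-bromo-4-methoxy-5-(methoxymethoxy)phenyl]-3-chloro-3H-diazirine
Conditions: aq NaOCl, LiCl, DMSO, pentane, 0 °C → rt
Reagents that add atoms: sodium hypochlorite, [Na+].[O-]Cl; lithium chloride, [Li+].[Cl-] (added chloride source for the same chlorine atom)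
Why: Graham oxidation: N-chlorination, base-induced N–N bond formation and substitution by chloride convert the amidine into the chlorodiazirine. The 4-methoxy group is twisted out of conjugation by its two ortho neighbours, which should temper the lability usual for donor-substituted chlorodiazirines.

Step 14
Reactants: 14 tert-butyl{[4,6-bis(methoxymethoxy)-5-(3-methylbut-2-en-1-yl)benzofuran-3-yl]oxy}dimethylsilane; 22 3-[3-bromo-4-methoxy-5-(methoxymethoxy)phenyl]-3-chloro-3H-diazirine
Product: 26 3-[3-bromo-4-methoxy-5-(methoxymethoxy)phenyl]-5,7-bis(methoxymethoxy)-6-(3-methylbut-2-en-1-yl)-4H-chromen-4-one, via arylchlorocarbene 23 (not isolated), via chlorocyclopropane 24 (not isolated), via 4-silyloxybenzopyrylium chloride 25 (not isolated)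
Conditions: 14 (1.5 equiv), 22 (added in portions), Na2CO3, MeCN, 50 °C, dark
Reagents that add atoms: none
Why: Proposed new method: Thermal loss of N2 from 22 gives the singlet arylchlorocarbene 23, an electrophilic carbene that should add in a [2+1] sense to the most electron-rich π bond present, the C2=C3 enol ether bond of 14, which is activated by the ring oxygen at one end and the silyloxy group at the other. Chlorocyclopropane 24 should then ionise with disrotatory opening of the bond it shares with the furan ring, pushed by both oxygen lone pairs, so that the carbene carbon becomes C3 bonded to C2 and C4 and the five-membered ring is enlarged to the six-membered cation 25 (two-electron electrocyclic opening, ring expansion by one carbon). Chloride then removes the silyl group and the chromone carbonyl of 26 appears. The closest known reactions are the carbon-atom insertion of arylchlorocarbenes from chlorodiazirines into indoles, pyrroles and indenes (Ciamician–Dennstedt type) and the halocarbene ring expansion of cyclic silyl enol ethers and of benzofurans; a 3-silyloxybenzofuran has not been used as substrate. No stereocentre is formed, since 24 is a transient mixture of diastereomers; the isomer with chloride on the concave face opens directly and the other needs ionisation assisted by the aryl and oxygen donors. The step needs chemoselectivity for the enol ether over the ring-A prenyl alkene, which rests on the far higher nucleophilicity of the doubly oxygenated double bond, on keeping 14 in excess while 22 is fed in, and on carrying bromine in place of prenyl on ring B. Regiochemistry is not in question, because the aryl group is delivered on the inserted carbon and can only end at C3. Na2CO3 keeps the medium free of acid so that 14 is not desilylated before it reacts.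

Step 15
Reactants: 26 3-[3-bromo-4-methoxy-5-(methoxymethoxy)phenyl]-5,7-bis(methoxymethoxy)-6-(3-methylbut-2-en-1-yl)-4H-chromen-4-one; 3 prenyl bromide (used as its zinc reagent)
Product: 27 5,7-bis(methoxymethoxy)-3-[4-methoxy-3-(methoxymethoxy)-5-(3-methylbut-2-en-1-yl)phenyl]-6-(3-methylbut-2-en-1-yl)-4H-chromen-4-one
Conditions: prenylzinc bromide (from 3, Zn, LiCl, THF), Pd(OAc)2 (2 mol%), CPhos (4 mol%), THF, rt
Reagents that add atoms: 3-methylbut-2-en-1-ylzinc bromide, CC(C)=CC[Zn]Br (made beforehand from 3 and zinc)
Why: Negishi coupling of an allylic zinc reagent; with the biarylphosphine CPhos, reductive elimination at the primary allyl terminus is favoured, which should give the linear prenyl arene and not the 1,1-dimethylallyl isomer. Coupling at room temperature should outrun addition of the zinc reagent to the vinylogous ester carbonyl.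

Step 16
Reactants: 27 5,7-bis(methoxymethoxy)-3-[4-methoxy-3-(methoxymethoxy)-5-(3-methylbut-2-en-1-yl)phenyl]-6-(3-methylbut-2-en-1-yl)-4H-chromen-4-one
Product: 29 {[5,7-bis(methoxymethoxy)-3-[4-methoxy-3-(methoxymethoxy)-5-(3-methylbut-2-en-1-yl)phenyl]-6-(3-methylbut-2-en-1-yl)-2H-chromen-4-yl]oxy}trimethylsilane, via lithium enolate 28 (not isolated)
Conditions: LiBH(s-Bu)3, THF, −78 °C; then Me3SiCl, Et3N, −78 → 0 °C; non-aqueous work-up
Reagents that add atoms: lithium tri-sec-butylborohydride, [Li+].CCC(C)[BH-](C(C)CC)C(C)CC (lithium of intermediate 28 only); chlorotrimethylsilane, C[Si](C)(C)Cl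
Why: The bulky borohydride should add hydride in a 1,4-sense to C2 of the chromone (conjugate reduction), and O-silylation of the enolate stores C3 as a prochiral sp2 carbon.

Step 17
Reactants: 29 {[5,7-bis(methoxymethoxy)-3-[4-methoxy-3-(methoxymethoxy)-5-(3-methylbut-2-en-1-yl)phenyl]-6-(3-methylbut-2-en-1-yl)-2H-chromen-4-yl]oxy}trimethylsilane
Product: 30 (3S)-5,7-bis(methoxymethoxy)-3-[4-methoxy-3-(methoxymethoxy)-5-(3-methylbut-2-en-1-yl)phenyl]-6-(3-methylbut-2-en-1-yl)chroman-4-one
Conditions: BINOL-derived N-triflylthiophosphoramide with 3,3'-bis(2,4,6-triisopropylphenyl) groups (5 mol%, of the handedness that delivers the 3S ketone), PhOH (1.1 equiv), toluene, 0 °C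
Reagents that add atoms: none
Why: Chiral Brønsted acid-catalysed enantioselective protonation of the silyl enol ether of a cyclic 2-aryl ketone, with phenol as stoichiometric proton source and silyl acceptor. The C3 stereocentre is set by catalyst control: the chiral acid protonates one face of the enol carbon inside its binaphthyl pocket, which should lead to the (3S)-ketone.

Step 18
Reactants: 30 (3S)-5,7-bis(methoxymethoxy)-3-[4-methoxy-3-(methoxymethoxy)-5-(3-methylbut-2-en-1-yl)phenyl]-6-(3-methylbut-2-en-1-yl)chroman-4-one
Product: 31 (3S)-5,7-dihydroxy-3-[3-hydroxy-4-methoxy-5-(3-methylbut-2-en-1-yl)phenyl]-6-(3-methylbut-2-en-1-yl)chroman-4-one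
Conditions: ZnBr2, n-PrSH, CH2Cl2, 0 °C, ca. 10 min; work-up at pH 5
Reagents that add atoms: none
Why: Lewis acid-assisted transfer of the methoxymethyl groups to the thiol (acetal exchange) should cleave all three MOM ethers within minutes in an aprotic medium. This limits both acid-catalysed enolisation at C3 and cyclisation of the prenyl groups onto the new phenols; the product is kept away from base throughout isolation.

## Compound list

1 | resorcinol | Oc1cccc(O)c1 | starting material
2 | 1,3-bis(methoxymethoxy)benzene | COCOc1cccc(OCOC)c1 | intermediate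
3 | prenyl bromide (1-bromo-3-methylbut-2-ene) | CC(C)=CCBr | starting material
4 | 2,6-bis(methoxymethoxy)phenyllithium | [Li]c1c(OCOC)cccc1OCOC | intermediate (not isolated)
5 | 1,3-bis(methoxymethoxy)-2-(3-methylbut-2-en-1-yl)benzene | CC(C)=CCc1c(OCOC)cccc1OCOC | intermediate
6 | 2-[3,5-bis(methoxymethoxy)-4-(3-methylbut-2-en-1-yl)phenyl]-4,4,5,5-tetramethyl-1,3,2-dioxaborolane | CC(C)=CCc1c(OCOC)cc(B2OC(C)(C)C(C)(C)O2)cc1OCOC | intermediate (not isolated)
7 | 3,5-bis(methoxymethoxy)-4-(3-methylbut-2-en-1-yl)phenol | CC(C)=CCc1c(OCOC)cc(O)cc1OCOC | intermediate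
8 | 2-[3,5-bis(methoxymethoxy)-4-(3-methylbut-2-en-1-yl)phenoxy]tetrahydro-2H-pyran (racemic) | CC(C)=CCc1c(OCOC)cc(OC2CCCCO2)cc1OCOC | intermediate
9 | 2-chloro-N-methoxy-N-methylacetamide | CON(C)C(=O)CCl | starting material
10 | [2,4-bis(methoxymethoxy)-3-(3-methylbut-2-en-1-yl)-6-(tetrahydro-2H-pyran-2-yloxy)phenyl]lithium | CC(C)=CCc1c(OCOC)cc(OC2CCCCO2)c([Li])c1OCOC | intermediate (not isolated)
11 | 2-chloro-1-[2,4-bis(methoxymethoxy)-3-(3-methylbut-2-en-1-yl)-6-(tetrahydro-2H-pyran-2-yloxy)phenyl]ethan-1-one (racemic) | CC(C)=CCc1c(OCOC)cc(OC2CCCCO2)c(C(=O)CCl)c1OCOC | intermediate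
12 | 2-chloro-1-[6-hydroxy-2,4-bis(methoxymethoxy)-3-(3-methylbut-2-en-1-yl)phenyl]ethan-1-one | CC(C)=CCc1c(OCOC)cc(O)c(C(=O)CCl)c1OCOC | intermediate (not isolated)
13 | 4,6-bis(methoxymethoxy)-5-(3-methylbut-2-en-1-yl)benzofuran-3(2H)-one | CC(C)=CCc1c(OCOC)cc2OCC(=O)c2c1OCOC | intermediate
14 | tert-butyl{[4,6-bis(methoxymethoxy)-5-(3-methylbut-2-en-1-yl)benzofuran-3-yl]oxy}dimethylsilane | CC(C)=CCc1c(OCOC)cc2occ(O[Si](C)(C)C(C)(C)C)c2c1OCOC | intermediate (key-step precursor)
15 | 5-bromovanillin (3-bromo-4-hydroxy-5-methoxybenzaldehyde) | COc1cc(C=O)cc(Br)c1O | starting material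
16 | 3-bromo-4,5-dihydroxybenzaldehyde | Oc1cc(C=O)cc(Br)c1O | intermediate
17 | 3-bromo-5-hydroxy-4-methoxybenzaldehyde | COc1c(O)cc(C=O)cc1Br | intermediate
18 | 3-bromo-4-methoxy-5-(methoxymethoxy)benzaldehyde | COCOc1cc(C=O)cc(Br)c1OC | intermediate
19 | 3-bromo-4-methoxy-5-(methoxymethoxy)benzonitrile | COCOc1cc(C#N)cc(Br)c1OC | intermediate
20 | lithium N,N'-bis(trimethylsilyl)-3-bromo-4-methoxy-5-(methoxymethoxy)benzamidinate | COCOc1cc(C(=N[Si](C)(C)C)N([Li])[Si](C)(C)C)cc(Br)c1OC | intermediate (not isolated)
21 | 3-bromo-4-methoxy-5-(methoxymethoxy)benzamidine hydrochloride | COCOc1cc(C(=N)N)cc(Br)c1OC.Cl | intermediate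
22 | 3-[3-bromo-4-methoxy-5-(methoxymethoxy)phenyl]-3-chloro-3H-diazirine | COCOc1cc(C2(Cl)N=N2)cc(Br)c1OC | intermediate (key-step precursor)
23 | [3-bromo-4-methoxy-5-(methoxymethoxy)phenyl]chlorocarbene | COCOc1cc([C]Cl)cc(Br)c1OC | intermediate (not isolated)
24 | 1-[3-bromo-4-methoxy-5-(methoxymethoxy)phenyl]-6b-(tert-butyldimethylsilyloxy)-1-chloro-4,6-bis(methoxymethoxy)-5-(3-methylbut-2-en-1-yl)-1a,6b-dihydro-1H-cyclopropa[b]benzofuran (racemic, mixture at C1) | CC(C)=CCc1c(OCOC)cc2OC3C(Cl)(c4cc(OCOC)c(OC)c(Br)c4)C3(O[Si](C)(C)C(C)(C)C)c2c1OCOC | intermediate (not isolated)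
25 | 3-[3-bromo-4-methoxy-5-(methoxymethoxy)phenyl]-4-(tert-butyldimethylsilyloxy)-5,7-bis(methoxymethoxy)-6-(3-methylbut-2-en-1-yl)chromenylium chloride | CC(C)=CCc1c(OCOC)cc2[o+]cc(-c3cc(OCOC)c(OC)c(Br)c3)c(O[Si](C)(C)C(C)(C)C)c2c1OCOC.[Cl-] | intermediate (not isolated)
26 | 3-[3-bromo-4-methoxy-5-(methoxymethoxy)phenyl]-5,7-bis(methoxymethoxy)-6-(3-methylbut-2-en-1-yl)-4H-chromen-4-one | COCOc1cc(-c2coc3cc(OCOC)c(CC=C(C)C)c(OCOC)c3c2=O)cc(Br)c1OC | intermediate (key-step product)
27 | 5,7-bis(methoxymethoxy)-3-[4-methoxy-3-(methoxymethoxy)-5-(3-methylbut-2-en-1-yl)phenyl]-6-(3-methylbut-2-en-1-yl)-4H-chromen-4-one | COCOc1cc(-c2coc3cc(OCOC)c(CC=C(C)C)c(OCOC)c3c2=O)cc(CC=C(C)C)c1OC | intermediate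
28 | lithium 5,7-bis(methoxymethoxy)-3-[4-methoxy-3-(methoxymethoxy)-5-(3-methylbut-2-en-1-yl)phenyl]-6-(3-methylbut-2-en-1-yl)-2H-chromen-4-olate | COCOc1cc(C2=C(O[Li])c3c(OCOC)c(CC=C(C)C)c(OCOC)cc3OC2)cc(CC=C(C)C)c1OC | intermediate (not isolated)
29 | {[5,7-bis(methoxymethoxy)-3-[4-methoxy-3-(methoxymethoxy)-5-(3-methylbut-2-en-1-yl)phenyl]-6-(3-methylbut-2-en-1-yl)-2H-chromen-4-yl]oxy}trimethylsilane | COCOc1cc(C2=C(O[Si](C)(C)C)c3c(OCOC)c(CC=C(C)C)c(OCOC)cc3OC2)cc(CC=C(C)C)c1OC | intermediate
30 | (3S)-5,7-bis(methoxymethoxy)-3-[4-methoxy-3-(methoxymethoxy)-5-(3-methylbut-2-en-1-yl)phenyl]-6-(3-methylbut-2-en-1-yl)chroman-4-one | COCOc1cc([C@H]2COc3cc(OCOC)c(CC=C(C)C)c(OCOC)c3C2=O)cc(CC=C(C)C)c1OC | intermediate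
31 | (3S)-5,7-dihydroxy-3-[3-hydroxy-4-methoxy-5-(3-methylbut-2-en-1-yl)phenyl]-6-(3-methylbut-2-en-1-yl)chroman-4-one | COc1c(O)cc([C@H]2COc3cc(O)c(CC=C(C)C)c(O)c3C2=O)cc1CC=C(C)C | target

## Step count and least certain steps

Total: 18 steps. Longest linear sequence: 12 steps (steps 1–7 and 14–18). The ring-B branch (steps 8–13) has 6 steps.

**Step 14 (key step).** The carbene may be consumed before it finds the enol ether: by addition to the ring-A prenyl alkene, by reaction with a second diazirine molecule, or by ylide formation at the acetal oxygens. The enol ether may also lose its silyl group and revert to the unreactive ketone, and the cyclopropane diastereomer with chloride on the convex face may open sluggishly or collapse to a 2-substituted coumaranone.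
Fallback by established isoflavone chemistry, from 8 back to 26: aryllithium 10 is trapped with N-methoxy-N-methylacetamide to give 1-[2,4-bis(methoxymethoxy)-3-(3-methylbut-2-en-1-yl)-6-(tetrahydro-2H-pyran-2-yloxy)phenyl]ethan-1-one F1. PPTS in MeOH frees 1-[6-hydroxy-2,4-bis(methoxymethoxy)-3-(3-methylbut-2-en-1-yl)phenyl]ethan-1-one F2. N,N-dimethylformamide dimethyl acetal converts it into (E)-3-(dimethylamino)-1-[6-hydroxy-2,4-bis(methoxymethoxy)-3-(3-methylbut-2-en-1-yl)phenyl]prop-2-en-1-one F3. Iodine in CHCl3/pyridine closes ring C to 3-iodo-5,7-bis(methoxymethoxy)-6-(3-methylbut-2-en-1-yl)-4H-chromen-4-one F4. The ring-B partner is made from commercial 3-bromo-2-methoxyphenol by MOM protection to 1-bromo-2-methoxy-3-(methoxymethoxy)benzene F5 and sterically governed C–H borylation ([Ir(OMe)(cod)]2, dtbpy, B2pin2) to 2-[3-bromo-4-methoxy-5-(methoxymethoxy)phenyl]-4,4,5,5-tetramethyl-1,3,2-dioxaborolane F6. Suzuki–Miyaura coupling of F4 with F6 (PdCl2(dppf), K2CO3, dioxane/water), in which the vinylic iodide should react well before the hindered aryl bromide, gives 26.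

**Step 17.** Poor facial selectivity is the main risk, because the enol carbon is flanked by the peri 5-OMOM group and by ring B with two meta substituents, a pattern outside the simple 2-aryl cycloalkanones. Uncatalysed protonation by phenol or premature hydrolysis of the trimethylsilyl enol ether would add racemic ketone.
Fallback from 27 back to 30: asymmetric transfer hydrogenation with dynamic kinetic resolution (RuCl[(S,S)-TsDPEN](p-cymene), HCO2H/Et3N, 40 °C; catalyst enantiomer chosen for the 3S series) reduces the C2=C3 bond and then the ketone to (3S,4S)-5,7-bis(methoxymethoxy)-3-[4-methoxy-3-(methoxymethoxy)-5-(3-methylbut-2-en-1-yl)phenyl]-6-(3-methylbut-2-en-1-yl)chroman-4-ol F7. Dess–Martin periodinane buffered with NaHCO3 then oxidises the alcohol to 30 under neutral conditions.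

**Step 18.** Erosion of the C3 configuration by Lewis or Brønsted acid-promoted enolisation during deprotection, and cyclisation of the ring-A prenyl group onto the freed 5- or 7-hydroxyl.
Fallback from 27 to 31, exchanging the protecting groups before C3 is created: HCl in MeOH removes the MOM groups from the achiral isoflavone to give 5,7-dihydroxy-3-[3-hydroxy-4-methoxy-5-(3-methylbut-2-en-1-yl)phenyl]-6-(3-methylbut-2-en-1-yl)-4H-chromen-4-one F8. TESOTf and 2,6-lutidine give 3-[4-methoxy-3-(triethylsilyloxy)-5-(3-methylbut-2-en-1-yl)phenyl]-6-(3-methylbut-2-en-1-yl)-5,7-bis(triethylsilyloxy)-4H-chromen-4-one F9. LiBH(s-Bu)3 followed by Me3SiCl gives {[3-[4-methoxy-3-(triethylsilyloxy)-5-(3-methylbut-2-en-1-yl)phenyl]-6-(3-methylbut-2-en-1-yl)-5,7-bis(triethylsilyloxy)-2H-chromen-4-yl]oxy}trimethylsilane F10. The chiral acid of the appropriate hand, with phenol, gives (3S)-3-[4-methoxy-3-(triethylsilyloxy)-5-(3-methylbut-2-en-1-yl)phenyl]-6-(3-methylbut-2-en-1-yl)-5,7-bis(triethylsilyloxy)chroman-4-one F11. HF·pyridine buffered with pyridine in THF at 0 °C frees 31 without strong acid or base.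

**Step 15.** The allylic zinc reagent may add to the chromone (at C4 or C2) faster than it cross-couples, and some branched 1,1-dimethylallyl isomer may form.
Fallback from 26 back to 27, with the polarity reversed: Miyaura borylation (B2pin2, PdCl2(dppf), KOAc, dioxane) gives 5,7-bis(methoxymethoxy)-3-[4-methoxy-3-(methoxymethoxy)-5-(4,4,5,5-tetramethyl-1,3,2-dioxaborolan-2-yl)phenyl]-6-(3-methylbut-2-en-1-yl)-4H-chromen-4-one F12. Palladium-catalysed allylation of this boronate with 3 (Pd(PPh3)4, K2CO3, THF/water), which proceeds through a π-allyl complex and couples at the less substituted terminus, gives 27.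

**Step 5.** Lithiation may stray to the doubly activated allylic–benzylic CH2 of the prenyl group, and the aryllithium may abstract a proton from the α-chloro amide instead of adding to it.
Fallback from 7 back to 13, without a second lithiation: ortho-formylation of the magnesium phenoxide (MgCl2, Et3N, paraformaldehyde, MeCN, reflux) gives 6-hydroxy-2,4-bis(methoxymethoxy)-3-(3-methylbut-2-en-1-yl)benzaldehyde F13. Dimethylsulfoxonium methylide (Me3S(O)I, NaH, DMSO) forms the epoxide, which the phenoxide opens in a 5-exo sense to 4,6-bis(methoxymethoxy)-5-(3-methylbut-2-en-1-yl)-2,3-dihydrobenzofuran-3-ol F14 (racemic). Dess–Martin periodinane oxidises it to 13.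

**Step 3.** The iridium boryl catalyst may hydroborate or borylate the prenyl alkene alongside the arene C–H bond.
Fallback from 2 back to 7, with the oxygen introduced before the alkene: the same borylation and oxidation on 2 give 3,5-bis(methoxymethoxy)phenol F15. TIPSCl and imidazole give [3,5-bis(methoxymethoxy)phenoxy]triisopropylsilane F16. Lithiation between the two acetal groups (the silyl ether does not direct) and copper-catalysed allylation with 3 give [3,5-bis(methoxymethoxy)-4-(3-methylbut-2-en-1-yl)phenoxy]triisopropylsilane F17, and TBAF frees 7.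

## Further compounds

F1 | step 14 | 1-[2,4-bis(methoxymethoxy)-3-(3-methylbut-2-en-1-yl)-6-(tetrahydro-2H-pyran-2-yloxy)phenyl]ethan-1-one | CC(C)=CCc1c(OCOC)cc(OC2CCCCO2)c(C(C)=O)c1OCOC
F2 | step 14 | 1-[6-hydroxy-2,4-bis(methoxymethoxy)-3-(3-methylbut-2-en-1-yl)phenyl]ethan-1-one | CC(C)=CCc1c(OCOC)cc(O)c(C(C)=O)c1OCOC
F3 | step 14 | (E)-3-(dimethylamino)-1-[6-hydroxy-2,4-bis(methoxymethoxy)-3-(3-methylbut-2-en-1-yl)phenyl]prop-2-en-1-one | CC(C)=CCc1c(OCOC)cc(O)c(C(=O)/C=C/N(C)C)c1OCOC
F4 | step 14 | 3-iodo-5,7-bis(methoxymethoxy)-6-(3-methylbut-2-en-1-yl)-4H-chromen-4-one | CC(C)=CCc1c(OCOC)cc2occ(I)c(=O)c2c1OCOC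
F5 | step 14 | 1-bromo-2-methoxy-3-(methoxymethoxy)benzene | COCOc1cccc(Br)c1OC
F6 | step 14 | 2-[3-bromo-4-methoxy-5-(methoxymethoxy)phenyl]-4,4,5,5-tetramethyl-1,3,2-dioxaborolane | COCOc1cc(B2OC(C)(C)C(C)(C)O2)cc(Br)c1OC
F7 | step 17 | (3S,4S)-5,7-bis(methoxymethoxy)-3-[4-methoxy-3-(methoxymethoxy)-5-(3-methylbut-2-en-1-yl)phenyl]-6-(3-methylbut-2-en-1-yl)chroman-4-ol | COCOc1cc([C@H]2COc3cc(OCOC)c(CC=C(C)C)c(OCOC)c3[C@H]2O)cc(CC=C(C)C)c1OC
F8 | step 18 | 5,7-dihydroxy-3-[3-hydroxy-4-methoxy-5-(3-methylbut-2-en-1-yl)phenyl]-6-(3-methylbut-2-en-1-yl)-4H-chromen-4-one | COc1c(O)cc(-c2coc3cc(O)c(CC=C(C)C)c(O)c3c2=O)cc1CC=C(C)C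
F9 | step 18 | 3-[4-methoxy-3-(triethylsilyloxy)-5-(3-methylbut-2-en-1-yl)phenyl]-6-(3-methylbut-2-en-1-yl)-5,7-bis(triethylsilyloxy)-4H-chromen-4-one | CC[Si](CC)(CC)Oc1cc(-c2coc3cc(O[Si](CC)(CC)CC)c(CC=C(C)C)c(O[Si](CC)(CC)CC)c3c2=O)cc(CC=C(C)C)c1OC
F10 | step 18 | {[3-[4-methoxy-3-(triethylsilyloxy)-5-(3-methylbut-2-en-1-yl)phenyl]-6-(3-methylbut-2-en-1-yl)-5,7-bis(triethylsilyloxy)-2H-chromen-4-yl]oxy}trimethylsilane | CC[Si](CC)(CC)Oc1cc(C2=C(O[Si](C)(C)C)c3c(O[Si](CC)(CC)CC)c(CC=C(C)C)c(O[Si](CC)(CC)CC)cc3OC2)cc(CC=C(C)C)c1OC
F11 | step 18 | (3S)-3-[4-methoxy-3-(triethylsilyloxy)-5-(3-methylbut-2-en-1-yl)phenyl]-6-(3-methylbut-2-en-1-yl)-5,7-bis(triethylsilyloxy)chroman-4-one | CC[Si](CC)(CC)Oc1cc([C@H]2COc3cc(O[Si](CC)(CC)CC)c(CC=C(C)C)c(O[Si](CC)(CC)CC)c3C2=O)cc(CC=C(C)C)c1OC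
F12 | step 15 | 5,7-bis(methoxymethoxy)-3-[4-methoxy-3-(methoxymethoxy)-5-(4,4,5,5-tetramethyl-1,3,2-dioxaborolan-2-yl)phenyl]-6-(3-methylbut-2-en-1-yl)-4H-chromen-4-one | COCOc1cc(-c2coc3cc(OCOC)c(CC=C(C)C)c(OCOC)c3c2=O)cc(B2OC(C)(C)C(C)(C)O2)c1OC
F13 | step 5 | 6-hydroxy-2,4-bis(methoxymethoxy)-3-(3-methylbut-2-en-1-yl)benzaldehyde | CC(C)=CCc1c(OCOC)cc(O)c(C=O)c1OCOC
F14 | step 5 | 4,6-bis(methoxymethoxy)-5-(3-methylbut-2-en-1-yl)-2,3-dihydrobenzofuran-3-ol (racemic) | CC(C)=CCc1c(OCOC)cc2OCC(O)c2c1OCOC
F15 | step 3 | 3,5-bis(methoxymethoxy)phenol | COCOc1cc(O)cc(OCOC)c1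
F16 | step 3 | [3,5-bis(methoxymethoxy)phenoxy]triisopropylsilane | COCOc1cc(OCOC)cc(O[Si](C(C)C)(C(C)C)C(C)C)c1
F17 | step 3 | [3,5-bis(methoxymethoxy)-4-(3-methylbut-2-en-1-yl)phenoxy]triisopropylsilane | CC(C)=CCc1c(OCOC)cc(O[Si](C(C)C)(C(C)C)C(C)C)cc1OCOC
A1 | alternative 1 | (3S)-5,7-bis(tert-butyldimethylsilyloxy)-3-[4-methoxy-3-(tert-butyldimethylsilyloxy)-5-(3-methylbut-2-en-1-yl)phenyl]-6-(3-methylbut-2-en-1-yl)chroman-4-one | COc1c(O[Si](C)(C)C(C)(C)C)cc([C@H]2COc3cc(O[Si](C)(C)C(C)(C)C)c(CC=C(C)C)c(O[Si](C)(C)C(C)(C)C)c3C2=O)cc1CC=C(C)C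
A2 | alternative 1 | 1-[2,4-bis(tert-butyldimethylsilyloxy)-6-methoxy-3-(3-methylbut-2-en-1-yl)phenyl]-2-diazo-2-[4-methoxy-3-(tert-butyldimethylsilyloxy)-5-(3-methylbut-2-en-1-yl)phenyl]ethan-1-one | COc1cc(O[Si](C)(C)C(C)(C)C)c(CC=C(C)C)c(O[Si](C)(C)C(C)(C)C)c1C(=O)C(=[N+]=[N-])c1cc(O[Si](C)(C)C(C)(C)C)c(OC)c(CC=C(C)C)c1
A3 | alternative 2 | 5-hydroxy-3-[4-methoxy-3-(methoxymethoxy)-5-(3-methylbut-2-en-1-yl)phenyl]-6-(3-methylbut-2-en-1-yl)-7-(triisopropylsilyloxy)-4H-chromen-4-one | COCOc1cc(-c2coc3cc(O[Si](C(C)C)(C(C)C)C(C)C)c(CC=C(C)C)c(O)c3c2=O)cc(CC=C(C)C)c1OC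
A4 | alternative 2 | 2-(2-diazoacetyl)-5-[4-methoxy-3-(methoxymethoxy)-5-(3-methylbut-2-en-1-yl)phenyl]-4H-pyran-4-one | COCOc1cc(-c2coc(C(=O)C=[N+]=[N-])cc2=O)cc(CC=C(C)C)c1OC
A5 | alternative 2 | triisopropyl[(5-methylhex-4-en-1-yn-1-yl)oxy]silane | CC(C)=CCC#CO[Si](C(C)C)(C(C)C)C(C)C
A6 | alternative 3 | (3S)-5,7-bis(methoxymethoxy)-3-[4-methoxy-3-(methoxymethoxy)-5-(3-methylbut-2-en-1-yl)phenyl]-6-(3-methylbut-2-en-1-yl)chroman-4-one | COCOc1cc([C@H]2COc3cc(OCOC)c(CC=C(C)C)c(OCOC)c3C2=O)cc(CC=C(C)C)c1OC
A7 | alternative 3 | (2S)-3-[3,5-bis(methoxymethoxy)-4-(3-methylbut-2-en-1-yl)phenoxy]-2-[4-methoxy-3-(methoxymethoxy)-5-(3-methylbut-2-en-1-yl)phenyl]propanoic acid | COCOc1cc([C@H](C(=O)O)COc2cc(OCOC)c(CC=C(C)C)c(OCOC)c2)cc(CC=C(C)C)c1OC
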